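**Retrosynthetic overview** (longipinane numbering: C1 ketone, C2=C3 with methyl on C3, cyclobutane C4–C5–C11–C10, C6 CMe2, C7, C8, C9, methyl on C10)
1. Feature: the enone bridge C1(=O)–C2=C3(CH3) spans C11 and C4 of the cyclobutane and is the aldol condensation product of two acetyl groups on C11 and C4. These are enantiotopic while the C6–C9 bridge (C7 ketone, C8=C9) lies in the mirror plane through C5 and C10.
2. Target ⇒ O7 acylation ⇒ Evans–Tishchenko reduction (C7, senecioate on O9) ⇒ catalyst-controlled C9 oxygenation ⇒ dienedione 14 ⇒ desymmetrising aldol condensation (C2=C3, six-membered ring) ⇒ meso diacetylbicyclo[4.1.1]octenone 12.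
3. 12 ⇒ acetyl radical addition across the central bond of acetylbicyclo[1.1.0]butane 10 ⇒ carbene cyclopropanation of C4=C5 in diazoketone 9 ⇒ Claisen rearrangement (quaternary C10) and diazo transfer on hydroxydienone 5 ⇒ [4+3] cycloadduct 3 ⇒ bromoketone 1 + 3-methylfuran 2.
4. Ring order: seven-membered ring first ([4+3]), then the cyclobutane (through the bicyclobutane), last the six-membered enone ring.

Key step: step 7

Assumption: the antipode of the chiral controller in step 8, (R,R)-QuinoxP*, is written as that taken to give the configuration shown; if the sense of induction is opposite, (S,S)-QuinoxP* is used. In step 7 the amine pseudoenantiomer that gives the drawn configuration is chosen by trial.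

Step 1
Reactants: 1 3-bromo-3-methylbutan-2-one; 2 3-methylfuran
Product: 3 racemic 2,2,6-trimethyl-8-oxabicyclo[3.2.1]oct-6-en-3-one
Conditions: Et3N, CF3CH2OH, 0 °C to rt
Reagents that add atoms: none
Why: [4+3] cycloaddition of the 1,1-dimethyl-2-oxyallyl cation (enolisation of 1, loss of bromide in the ionising solvent) with the furan, in which the unhindered CH2 terminus should bond to the more nucleophilic C2 of 3-methylfuran, so the methyl sits on the alkene carbon next to the CH2-bearing bridgehead and the oxygen bridge fixes the bridgeheads cis (the 2,2,7-trimethyl regioisomer is removed by chromatography).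

Step 2
Reactants: 3 racemic 2,2,6-trimethyl-8-oxabicyclo[3.2.1]oct-6-en-3-one
Product: 5 racemic 6-hydroxy-4,7,7-trimethylcyclohepta-2,4-dien-1-one, via trimethylsilyl ether 4 (not isolated)
Conditions: TMSOTf, Et3N, CH2Cl2, −78 to 0 °C; then citric acid, MeOH, 0 °C
Reagents that add atoms: trimethylsilyl trifluoromethanesulfonate, C[Si](C)(C)OS(=O)(=O)C(F)(F)F (silyl group present in 4 only)
Why: Silyl enol ether formation at the only enolisable carbon followed by silyl-assisted β-elimination of the bridging oxygen (E1cB-type opening of an 8-oxabicyclo[3.2.1]octenone) gives the conjugated dienone, and trapping the oxygen as its silyl ether avoids a free β-alkoxide next to the quaternary carbon and hence retro-aldol cleavage.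

Step 3
Reactants: 5 racemic 6-hydroxy-4,7,7-trimethylcyclohepta-2,4-dien-1-one; 6 but-3-yn-2-one
Product: 7 racemic (E)-4-[(2,2,6-trimethyl-3-oxocyclohepta-4,6-dien-1-yl)oxy]but-3-en-2-one
Conditions: PMe3 (10 mol%), CH2Cl2, 0 °C
Reagents that add atoms: none
Why: Phosphine-catalysed oxa-Michael addition of the secondary alcohol to the ynone gives the (E)-β-alkoxy enone, which is the allyl vinyl ether needed next; no stereocentre is formed.

Step 4
Reactants: 7 racemic (E)-4-[(2,2,6-trimethyl-3-oxocyclohepta-4,6-dien-1-yl)oxy]but-3-en-2-one
Product: 9 racemic 4-(1-diazo-2-oxopropyl)-4,7,7-trimethylcyclohepta-2,5-dien-1-one, via formyl ketone 8 (not isolated)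
Conditions: toluene, 150 °C (sealed tube); then 4-acetamidobenzenesulfonyl azide, Et3N, MeCN, 0 °C to rt
Reagents that add atoms: 4-acetamidobenzenesulfonyl azide, CC(=O)Nc1ccc(cc1)S(=O)(=O)N=[N+]=[N-]
Why: Claisen rearrangement of the allyl β-acyl vinyl ether delivers the acetyl-bearing carbon C11 suprafacially to C10 (new quaternary centre, racemic) and moves the alkene to C4=C5, and the α-formyl ketone then undergoes Regitz deformylative diazo transfer.

Step 5
Reactants: 9 racemic 4-(1-diazo-2-oxopropyl)-4,7,7-trimethylcyclohepta-2,5-dien-1-one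
Product: 10 racemic 8-acetyl-3,3,7-trimethyltricyclo[5.1.0.0(2,8)]oct-5-en-4-one (bicyclo[1.1.0]butane with central bond C4–C11 and acetyl on C11; wings C5 and C10 joined by the CMe2–C(=O)–CH=CH bridge)
Conditions: Rh2(OAc)4 (1 mol%), CH2Cl2, −40 °C to rt, slow addition of 9
Reagents that add atoms: none
Why: Proposed new method: the dirhodium carbene at C11 has no β-hydrogen (C10 is quaternary) and the only electron-rich alkene within reach is the allylic C4=C5 (the C8=C9 enone alkene is deactivated), so intramolecular cyclopropanation should close the second three-membered ring with the ring fusion dictated by the tether; the closest known reaction is the dirhodium-catalysed bicyclobutanation of α-allyl-α-diazo esters.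

Step 6
Reactants: 10 racemic 8-acetyl-3,3,7-trimethyltricyclo[5.1.0.0(2,8)]oct-5-en-4-one; 11 pyruvic acid
Product: 12 7,8-diacetyl-1,5,5-trimethylbicyclo[4.1.1]oct-2-en-4-one (meso when the acetyl groups are cis; taken on as the mixture of C7/C8 epimers)
Conditions: 4CzIPN (2 mol%), K2HPO4, DMSO, blue LEDs, rt
Reagents that add atoms: none
Why: Strain-release Giese-type addition in which the acetyl radical from photocatalytic decarboxylation of pyruvate adds to the unsubstituted bridgehead C4 of the acyl bicyclobutane and the α-keto radical at C11 is reduced and protonated; both new centres are α to ketones and epimerisable, so no control is needed.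

Step 7
Reactants: 12 7,8-diacetyl-1,5,5-trimethylbicyclo[4.1.1]oct-2-en-4-one (epimer mixture)
Product: 14 (4R,5S,10R,11R)-longipina-2,8-diene-1,7-dione, via aldol ketol 13 (not isolated)
Conditions: 9-amino-9-deoxy-epi-quinidine or 9-amino-9-deoxy-epi-quinine (20 mol%, the one appropriate for 14), CF3CO2H (40 mol%), toluene, 40 °C
Reagents that add atoms: none
Why: The primary amine forms an enamine from one acetyl group, whose terminal carbon (future C2) adds to the acid-activated carbonyl of the other acetyl (future C3), and E1cB dehydration of the ketol gives the C2=C3 enone; the closest known reaction is the cinchona-primary-amine-catalysed desymmetrising aldol condensation of 4-substituted heptane-2,6-diones to 5-substituted 3-methylcyclohex-2-enones. The six-membered ring closes in the 6-enolendo-exo-trig mode across the cis-1,3 positions of the cyclobutane, giving the bicyclo[3.1.1]heptenone unit. No new stereogenic atom is made; C4, C5, C10 and C11 are fixed together by which acetyl acts as the enamine (it ends as C1/C2 on C11) and which as the acceptor (it ends as C3 with its methyl, on C4), and the chiral amine salt makes this choice. The selectivity needed is between the two enantiotopic acetyl groups, while the constitution is secured by the mirror symmetry of the substrate and by the absence of other enolisable positions (C6 and C10 quaternary, C8 vinylic). Only the epimer with both acetyl groups on the face away from the C6–C9 bridge can reach the transition state, and the others feed it by enol or enamine epimerisation at C4 and C11, so the mixture should converge.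

Step 8
Reactants: 14 (4R,5S,10R,11R)-longipina-2,8-diene-1,7-dione
Product: 16 (4R,5S,9R,10R,11R)-9-hydroxylongipin-2-ene-1,7-dione, via C9 boronate 15 (not isolated)
Conditions: CuCl (5 mol%), NaOt-Bu (10 mol%), (R,R)-QuinoxP* (6 mol%), B2pin2, MeOH, THF, rt; then NaBO3·4H2O, THF/H2O, 0 °C to rt
Reagents that add atoms: bis(pinacolato)diboron, CC1(C)OB(OC1(C)C)B1OC(C)(C)C(C)(C)O1 (boryl group of 15); sodium perborate, [Na+].[Na+].O[B-]1(O)OO[B-](O)(O)OO1 (hydroxyl oxygen of 16)
Why: Copper-catalysed enantioselective conjugate borylation under ligand control, needed because the two faces of the planar C7–C9 enone differ only by remote groups, puts boron on the C9 face syn to C11 and reacts only at the β-monosubstituted C8=C9 enone (the β,β-disubstituted C2=C3 enone is much slower); perborate oxidation then replaces boron by hydroxyl with retention.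

Step 9
Reactants: 16 (4R,5S,9R,10R,11R)-9-hydroxylongipin-2-ene-1,7-dione; 17 3-methylbut-2-enal
Product: 18 (4R,5S,7R,9R,10R,11R)-7-hydroxy-1-oxolongipin-2-en-9-yl 3-methylbut-2-enoate
Conditions: SmI2 (20 mol%), THF, −10 °C
Reagents that add atoms: none
Why: Evans–Tishchenko reduction in which the samarium-bound hemiacetal formed at O9 transfers hydride intramolecularly to the C7 ketone through a six-membered transition state, giving the 1,3-anti relationship (C7 R), leaving the senecioyl group on O9 and not touching the C1 enone, which has no hydroxyl within reach.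

Step 10
Reactants: 18 (4R,5S,7R,9R,10R,11R)-7-hydroxy-1-oxolongipin-2-en-9-yl 3-methylbut-2-enoate; 19 3-methylbutanoic anhydride
Product: 20 the target (4R,5S,7R,9R,10R,11R)-7-(3-methylbutanoyloxy)-1-oxolongipin-2-en-9-yl 3-methylbut-2-enoate
Conditions: DMAP, Et3N, CH2Cl2, rt to 40 °C
Reagents that add atoms: none
Why: DMAP-catalysed acyl transfer (Steglich-type acylation) to the remaining hindered secondary hydroxyl; no stereocentre is touched.

**Compound list**
1 | 3-bromo-3-methylbutan-2-one | CC(=O)C(C)(C)Br | starting material
2 | 3-methylfuran | Cc1ccoc1 | starting material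
3 | 2,2,6-trimethyl-8-oxabicyclo[3.2.1]oct-6-en-3-one (racemic; one enantiomer drawn) | CC1=C[C@@H]2C(C)(C)C(=O)C[C@H]1O2 | intermediate
4 | 4,7,7-trimethyl-6-(trimethylsilyloxy)cyclohepta-2,4-dien-1-one (racemic; not isolated) | C[Si](C)(C)O[C@@H]1C=C(C)C=CC(=O)C1(C)C | intermediate
5 | 6-hydroxy-4,7,7-trimethylcyclohepta-2,4-dien-1-one (racemic) | O=C1C=CC(C)=C[C@@H](O)C1(C)C | intermediate
6 | but-3-yn-2-one | CC(=O)C#C | starting material
7 | (E)-4-[(2,2,6-trimethyl-3-oxocyclohepta-4,6-dien-1-yl)oxy]but-3-en-2-one (racemic) | CC(=O)/C=C/O[C@@H]1C=C(C)C=CC(=O)C1(C)C | intermediate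
8 | 3-oxo-2-(1,4,4-trimethyl-5-oxocyclohepta-2,6-dien-1-yl)butanal (racemic at the ring carbon; side-chain centre labile; not isolated) | CC(=O)C(C=O)[C@@]1(C)C=CC(C)(C)C(=O)C=C1 | intermediate
9 | 4-(1-diazo-2-oxopropyl)-4,7,7-trimethylcyclohepta-2,5-dien-1-one (racemic) | CC(=O)C(=[N+]=[N-])[C@@]1(C)C=CC(C)(C)C(=O)C=C1 | intermediate
10 | 8-acetyl-3,3,7-trimethyltricyclo[5.1.0.0(2,8)]oct-5-en-4-one (racemic) | CC(=O)[C@]12[C@@H]3[C@@]1(C)C=CC(=O)C(C)(C)[C@H]23 | intermediate
11 | pyruvic acid | CC(=O)C(=O)O | starting material
12 | 7,8-diacetyl-1,5,5-trimethylbicyclo[4.1.1]oct-2-en-4-one (meso isomer with both acetyl groups anti to the four-carbon bridge drawn; used as epimer mixture) | C1=CC(=O)C(C)(C)[C@@H]2[C@@H](C(C)=O)[C@@]1(C)[C@H]2C(C)=O | intermediate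
13 | 3-hydroxylongipin-8-ene-1,7-dione (aldol ketol; ring-fusion centres as in 14; carbinol configuration not defined; not isolated) | C1=CC(=O)C(C)(C)[C@@H]2[C@H]3C(=O)CC(C)(O)[C@@H]2[C@]31C | intermediate
14 | (4R,5S,10R,11R)-longipina-2,8-diene-1,7-dione | C1=CC(=O)C(C)(C)[C@@H]2[C@H]3C(=O)C=C(C)[C@@H]2[C@]31C | intermediate
15 | (9R)-9-(4,4,5,5-tetramethyl-1,3,2-dioxaborolan-2-yl)longipin-2-ene-1,7-dione (not isolated) | CC1(C)OB(OC1(C)C)[C@@H]2CC(=O)C(C)(C)[C@@H]3[C@H]4C(=O)C=C(C)[C@@H]3[C@]42C | intermediate
16 | (4R,5S,9R,10R,11R)-9-hydroxylongipin-2-ene-1,7-dione | O[C@@H]1CC(=O)C(C)(C)[C@@H]2[C@H]3C(=O)C=C(C)[C@@H]2[C@]31C | intermediate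
17 | 3-methylbut-2-enal | CC(C)=CC=O | starting material
18 | (4R,5S,7R,9R,10R,11R)-7-hydroxy-1-oxolongipin-2-en-9-yl 3-methylbut-2-enoate | CC(C)=CC(=O)O[C@@H]1C[C@@H](O)C(C)(C)[C@@H]2[C@H]3C(=O)C=C(C)[C@@H]2[C@]31C | intermediate
19 | 3-methylbutanoic anhydride | CC(C)CC(=O)OC(=O)CC(C)C | starting material
20 | (4R,5S,7R,9R,10R,11R)-7-(3-methylbutanoyloxy)-1-oxolongipin-2-en-9-yl 3-methylbut-2-enoate | CC(C)=CC(=O)O[C@@H]1C[C@@H](OC(=O)CC(C)C)C(C)(C)[C@@H]2[C@H]3C(=O)C=C(C)[C@@H]2[C@]31C | target

**Total step count:** 10. **Longest linear sequence:** 10.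

**Steps most likely to fail**

Step 5 (bears the label). The rhodium carbene may be consumed by dimerisation, by attack on the enone alkene C8=C9 or by a 1,2-vinyl shift, because closure of the second three-membered ring is slow. The fallback uses no metal carbene. Compound 9 is heated in toluene (90–110 °C) so that the diazo group adds as a 1,3-dipole across C4=C5, giving the cyclopropane-fused 1-pyrazoline F1. Irradiation at about 350 nm then expels dinitrogen and the 1,3-diradical closes the C11–C5 bond. The fallback sets out from 9 and comes back at 10.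

Step 7. The amine may discriminate poorly between the enantiotopic acetyl groups, closure of the strained bicyclo[3.1.1]heptenone may be slow, or the cyclobutane may open by retro-Michael cleavage of the 1,5-diketone. The fallback replaces asymmetric catalysis by resolution. From 12 the ring is closed with an achiral amine salt (pyrrolidine, AcOH) or KOH in MeOH, both ordinary aldol condensations, to give the racemate, that is 14 together with its mirror image ent-longipina-2,8-diene-1,7-dione F2. Preparative chromatography on a chiral stationary phase separates the two, and the route is rejoined at 14.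

Step 6. The acetyl radical may also add to C9 of the enone, and the acyl bicyclobutane may be opened reductively by the photocatalyst. The fallback is polar opening followed by cross-electrophile coupling. From 10, HBr (1 equiv, Et2O, −20 °C) adds across the central bond (bromide to C4, proton to C11) to give 7-acetyl-8-bromo-1,5,5-trimethylbicyclo[4.1.1]oct-2-en-4-one F3. Nickel-catalysed reductive acylation of this secondary bromide with acetic anhydride (Ni(acac)2, 4,4′-di-tert-butyl-2,2′-bipyridine, Zn, MgCl2, DMA) then gives 12, where the route is rejoined.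

**Further compounds**
F1 | step 5 | cyclopropane-fused 1-pyrazoline from 9 (racemic; diazo carbon bonded to C10 and C4, N=N closing onto C5) | CC(=O)[C@]12N=N[C@@H]3[C@H]1[C@@]2(C)C=CC(=O)C3(C)C
F2 | step 7 | (4S,5R,10S,11S)-longipina-2,8-diene-1,7-dione (enantiomer of 14) | C1=CC(=O)C(C)(C)[C@H]2[C@@H]3C(=O)C=C(C)[C@H]2[C@@]31C
F3 | step 6 | 7-acetyl-8-bromo-1,5,5-trimethylbicyclo[4.1.1]oct-2-en-4-one (racemic epimer mixture; one isomer drawn) | C1=CC(=O)C(C)(C)[C@@H]2[C@@H](Br)[C@@]1(C)[C@H]2C(C)=O
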